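Decide first to treat the two hands as equal and use that as the zero of your scale, since a single-handed catalyst may move you off it.

in all of them: left-handed substrate 20 mM; right-handed substrate 20 mM; free catalyst 4.7 mol%; added ligand 4.9 mM
- Friday's: reagent 3 equiv; run made earlier
- flask: reagent 1.50 equiv

Friday's run (percent of the left-handed substrate and right-handed substrate together charged)

| time / h | left-handed product / % |
|---|---|
| 0.417 | 1.9 |
| 1.33 | 4.7 |
| 2.00 | 6.9 |
| 3.00 | 7.6 |
| 5.00 | 10.0 |
| 6.00 | 10.0 |

(standard deviation of a reading: 0.3 percentage points)

- free catalyst is single-handed; left-handed substrate and right-handed substrate are mirror images of each other, charged as a racemate, each of them at the stated concentration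
- no earlier run changes the charge of reagent; that part of a forecast is a guess

* apparent order in reagent when 5.0 % of the left-handed substrate and right-handed substrate together are converted (percent change of the rate of making left-handed product for one percent more reagent charged)

With equal hands, 5.0 % converted together means 2.50 % of left-handed product in this flask; call that the mark. In Friday's run the left-handed product stands at 10.0 % at 5.00 h and again at 6.00 h. That is below the half of the charge that was left-handed substrate, so I read the stop as free catalyst dying on a clock. The rate is then a fixed fraction per hour of the gap to the plateau.

If the plateau follows c(reagent) to the first power, this flask, with 1.50 equiv against Friday's 3 equiv, levels off at 5.00 %. Its clock factor is 2.00: the plateau divided by the gap between plateau and mark. More reagent widens that gap while the mark stays put, so the order at the mark is the plain order times this factor, and I commit to 2.00.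

The weak link is the first power, which no run tests. With a square root the plateau is 7.07 %, the factor 1.55 and the order 0.775. I keep the first power, as a guess.

The forecast says 1, lower than my figure, and calls it “a guess, skewed upward”.

The flask gives 2.2.

    reagent + free catalyst + right-handed substrate → free catalyst + right-handed product (k = 896 L² mol⁻² h⁻¹)
    free catalyst + added ligand ⇌ idle complex (K = 580 L mol⁻¹, k = 7.27 L mol⁻¹ h⁻¹)
    reagent + free catalyst + left-handed substrate → free catalyst + left-handed product (k = 1870 L² mol⁻² h⁻¹)
    free catalyst → spent catalyst (k = 0.343 h⁻¹)

In this flask at 20.0 h, spent catalyst holds 92.0 % of the catalyst charged, while 88 % of the left-handed substrate remains. Reckoned with the clock factor, and taking the plateau to double with the charge, twice the free catalyst multiplies the rate at the mark by one plus that factor, 3.00, and the run with that charge gives 3.07.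

The numbers in the tables were computed from invented constants.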